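Begin with the easy step: add electrophile and target in the last row of each earlier run below, and hold the sum against the charge.

all flasks: electrophile 20 mM

| flask | nucleophile | remark | time |
|---|---|---|---|
| noon | 13 mM | run made earlier |  |
| winter | 27 mM | run made earlier |  |
| larch | 16.0 mM |  | 10 d |
| cedar | 32.0 mM |  | 10 d |

- noon (time / d: electrophile / %, target / %): 0.417: 90, 13; 0.625: 82, 15; 1.04: 76, 21; 1.67: 71, 25; 3.00: 60, 26; 5.00: 57, 25
- winter (time / d: electrophile / %, target / %): 0.833: 60, 38; 1.67: 43, 44; 2.50: 38, 48; 3.00: 31, 49; 4.00: 23, 52; 5.00: 24, 49

(each reading ± 2 percentage points)



- part of the electrophile that has reacted at the end, larch
- part of the electrophile that has reacted at the end, cedar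
- what raising the concentration of nucleophile from its lowest to its highest value here does to the part of the electrophile that has reacted (changes below 5 percentage points count as none) (it falls / no change / it rises)

The sum is 82.0% in noon and 73.0% in winter, so some electrophile sits in something unread. Noon hints at what it is, for between 1.67 d and 5.00 d the electrophile falls by 14 percentage points while the target stays near 25%. Guess, as my own reading, that the unread part holds two electrophile units, a finished target taken by one further electrophile, so that target ever made is the target read plus half the gap.

Now reckon nucleophile charged per unit of electrophile consumed in two ways. Counting electrophile lost gives 1.51 in noon and 1.78 in winter. Counting target ever made gives the nucleophile price, nucleophile charged per target ever made, of 1.91 in noon and 2.16 in winter. The two runs part by 0.265 on the first count and by 0.248 on the second, too close to choose between, so test each within noon: between its last two rows the first count slides from 1.62 to 1.51, further than the second, which goes from 1.97 to 1.91. With a scatter of 2 points on each reading this test is weak, but lean on it and carry the price.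

Solve both ends for larch. Its nucleophile buys 41.8% of the electrophile as target, and if each target takes one further electrophile the top end is twice that, 83.6%. On this guess, the part of noon's target ever made that a further electrophile has taken is 0.265 at 5.00 d; doubled as a rough allowance for the longer time, it joins the ends at 64.0%. Cedar's lower end is 83.7% and its top is the charge itself, so take the middle, 91.8%.

The forecast gives 52% for larch (46% to 59%) and 84% for cedar (77% to 92%), and says it rises, holding that “Both runs therefore look like plateaus set by the nucleophile charge”. My larch figure lies above its range, and my cedar figure stands at the top of its range.

At the end 60.8% of the electrophile has reacted in larch and 93.2% in cedar, and the answer on the trend is that it rises, by 32 points.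

    electrophile + nucleophile → acid set free + target (k = 0.0230 /M/min)
    nucleophile + acid set free ⇌ protonated nucleophile, settled at all times (K = 2.60 × 10⁵ /M)
    target → over-reaction product (k = 1.30 × 10⁻⁶ /min)
    electrophile + target → side product (k = 0.00550 /M/min)
    crystals ⇌ acid set free, rate k5*(cs5 - [acid set free]) while solid is left; crystals form when [acid set free] > cs5 (solubility = 3.90 mM, k = 0.00260 /min)

In larch at 10.0 d, with the nucleophile, the limiting reagent, down to 0.571% of its charge, target, half the side product and over-reaction product give a price of 1.97. Now take the neighbouring flask, larch with 12 mM of electrophile: the carried price puts its lower end at 69.7%, and it ends at 78.7% reacted, holding 48.1% target and 29.7% side product, at a price of 2.09.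

The numbers in the tables are calculated with constants of no real substance, noise included.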